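## Retrosynthetic overview

1. Epoxytwinol A ⇒ two copies of one (2R)-2H-pyran. A head-to-head formal [4+4] cycloaddition makes C3–C3′ and C6–C6′ and closes the central cycloocta-1,5-diene, the last ring formed.
2. 2H-Pyran ⇒ dienal by oxa-6π electrocyclization ⇒ epoxyquinol monomer diol by oxidation of its CH2OH. Oxidation, ring closure and dimerization run in one flask.
3. Monomer ⇒ α-iodo epoxy-enone + (E)-propenylboronic acid (Suzuki). Epoxide ⇒ cis-diol with net retention, through an orthoester and a bromoacetate (double inversion).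
4. γ-Hydroxy-enone ⇒ endoperoxide (Kornblum–DeLaMare) ⇒ cyclohexadiene + singlet oxygen ([4+2], anti to the acetonide).
5. Diene ⇒ (−)-shikimic acid. The carbocycle, the C3/C4 oxygens (future epoxide carbons) and the carboxyl carbon (future pyran CH–O) are bought. Ring order: carbocycle → epoxide → pyran → cyclooctadiene.

Assumption: operations telescoped on unpurified material count as one step. Natural (3R,4S,5R)-shikimic acid and (E)-prop-1-enylboronic acid are bought.

## Route

Step 1
Reactants: 1 (−)-shikimic acid
Product: 3 methyl 3,4-O-isopropylideneshikimate, via methyl shikimate 2 (not isolated)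
Conditions: CSA (cat.), MeOH, reflux; evaporate; Me2C(OMe)2, acetone, rt
Reagents that add atoms: methanol, CO; 2,2-dimethoxypropane, COC(C)(C)OC
Why: Fischer esterification followed by acid-catalysed transketalisation, which takes the only cis-1,2-diol (C3/C4), leaves C5–OH free and touches no stereocentre.

Step 2
Reactants: 3 methyl 3,4-O-isopropylideneshikimate
Product: 5 methyl (3aR,7aS)-2,2-dimethyl-3a,7a-dihydro-1,3-benzodioxole-5-carboxylate (diene ester), via 5-O-triflate 4 (not isolated)
Conditions: Tf2O, pyridine, CH2Cl2, −20 °C; crude triflate, CsOAc, DMF, rt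
Reagents that add atoms: trifluoromethanesulfonic anhydride, O=S(=O)(OS(=O)(=O)C(F)(F)F)C(F)(F)F (its CF3SO2 group is in 4 only)
Why: Triflation and mild-base anti-elimination of the vinylogously acidic C6–H (H4 is syn to the triflate and cannot compete) give the conjugated diene, keeping the bought C3/C4 centres and erasing C5, which is not needed.

Step 3
Reactants: 5 diene ester
Product: 6 [(3aR,7aS)-2,2-dimethyl-3a,7a-dihydro-1,3-benzodioxol-5-yl]methanol (dienol)
Conditions: DIBAL-H (2.5 equiv), CH2Cl2, −78 °C; Rochelle salt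
Reagents that add atoms: none
Why: DIBAL-H 1,2-reduction of the dienoate gives the primary allylic alcohol at −78 °C without touching the ketal or the diene, and 6 is used at once to avoid Diels–Alder self-dimerization.

Step 4
Reactants: 6 dienol
Product: 8 (4S,5R,6R)-4-hydroxy-3-(hydroxymethyl)-5,6-(isopropylidenedioxy)cyclohex-2-en-1-one, via endoperoxide 7 (not isolated)
Conditions: O2, TPP (1 mol %), visible light, CH2Cl2, −20 °C; then Et3N, 0 °C → rt
Reagents that add atoms: dioxygen, O=O
Why: Singlet-oxygen [4+2] cycloaddition on the face anti to the acetonide sets the carbinol centre (4S), and the Kornblum–DeLaMare rearrangement removes the less hindered bridgehead H, remote from CH2OH, to give the better stabilised β,β-disubstituted enone.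

Step 5
Reactants: 8 enone diol
Product: 9 di-tert-butylsilylene acetal of 8 (six-membered ring O–CH2–C3–C4–O–Si)
Conditions: t-Bu2Si(OTf)2, 2,6-lutidine, DMF, 0 °C
Reagents that add atoms: di-tert-butylsilyl bis(trifluoromethanesulfonate), CC(C)(C)[Si](OS(=O)(=O)C(F)(F)F)(OS(=O)(=O)C(F)(F)F)C(C)(C)C
Why: Silylene acetal formation masks the 1,3-diol in one operation with a group that cannot take part as a neighbouring group and is stable to mild acid and base.

Step 6
Reactants: 9 silylene acetonide
Product: 10 di-tert-butylsilylene acetal (on 4-O and CH2O) of (4S,5R,6R)-4,5,6-trihydroxy-3-(hydroxymethyl)cyclohex-2-en-1-one (free cis-5,6-diol)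
Conditions: TFA–H2O (4:1), CH2Cl2, 0 °C, short
Reagents that add atoms: none
Why: Acid hydrolysis of the isopropylidene ketal frees the cis-diol, while the hindered 1,3-dioxasilinane survives brief aqueous acid and no C–O bond at a stereocentre breaks.

Step 7
Reactants: 10 cis-diol
Product: 13 di-tert-butylsilylene acetal of (4S,5R,6R)-5,6-epoxy-4-hydroxy-3-(hydroxymethyl)cyclohex-2-en-1-one, via cyclic orthoacetate 11 (not isolated), via trans-bromoacetate 12 (not isolated)
Conditions: MeC(OMe)3, PPTS (cat.), CH2Cl2, rt; evaporate; AcBr, CH2Cl2, 0 °C; evaporate; K2CO3, MeOH, 0 °C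
Reagents that add atoms: trimethyl orthoacetate, COC(C)(OC)OC (in 11 and 12 only); acetyl bromide, CC(=O)Br (Br in 12 only)
Why: In this Kolb–Sharpless diol-to-epoxide sequence bromide opens the acetoxonium ion by SN2 at the α-keto carbon (first inversion) and the alkoxide freed by methanolysis displaces bromide (second inversion), so the epoxide sits on the face of the bought diol, anti to C4–O.

Step 8
Reactants: 13 epoxy-enone
Product: 14 2-iodo derivative of 13
Conditions: I2, PhI(OCOCF3)2, pyridine, CH2Cl2, rt, dark
Reagents that add atoms: iodine, II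
Why: α-Iodination of the enone by addition–elimination with CF3CO2I works on β-substituted enones because the β-alkyl groups stabilise the developing cation, and the stereocentres are untouched.

Step 9
Reactants: 14 iodo-enone; 15 (E)-prop-1-enylboronic acid
Product: 16 di-tert-butylsilylene acetal of the epoxyquinol monomer (2-[(E)-prop-1-enyl] derivative of 13)
Conditions: Pd(PhCN)2Cl2 (5 mol %), AsPh3, Ag2O, THF–H2O (8:1), rt
Reagents that add atoms: (E)-prop-1-enylboronic acid (15), C/C=C/B(O)O
Why: Suzuki–Miyaura coupling under Ag2O/AsPh3 conditions suited to base-sensitive 2-iodoenones proceeds at rt with retention of the E geometry.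

Step 10
Reactants: 16 protected monomer
Product: 17 (4S,5R,6R)-5,6-epoxy-4-hydroxy-3-(hydroxymethyl)-2-[(E)-prop-1-enyl]cyclohex-2-en-1-one (epoxyquinol monomer)
Conditions: HF·pyridine, pyridine, THF, 0 °C
Reagents that add atoms: none
Why: Buffered fluoride desilylation cleaves both Si–O bonds without opening the deactivated α,β-epoxy ketone and without the basic conditions that would allow Payne rearrangement.

Step 11
Reactants: 17 epoxyquinol monomer (two molecules)
Product: 20 epoxytwinol A, via dienal 18 (not isolated), via 2H-pyran 19 (not isolated)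
Conditions: MnO2, CH2Cl2, 0 °C → rt; filter, concentrate; neat film, rt, dark, 12–24 h; SiO2 chromatography
Reagents that add atoms: none
Why: Chemoselective MnO2 oxidation of the primary allylic alcohol gives dienal 18, which closes reversibly by oxa-6π electrocyclization, and two (2R)-pyrans 19 join head-to-head in a formal [4+4] cycloaddition on the face anti to both methyl and epoxide, so the three bought or derived ring centres set all six new ones (2R,3S,6S in each half).

## Compound list

1 | (−)-shikimic acid, (3R,4S,5R) | O=C(O)C1=C[C@@H](O)[C@@H](O)[C@H](O)C1 | starting material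
2 | methyl shikimate | COC(=O)C1=C[C@@H](O)[C@@H](O)[C@H](O)C1 | intermediate
3 | methyl 3,4-O-isopropylideneshikimate, (3aR,7R,7aS) | COC(=O)C1=C[C@H]2OC(C)(C)O[C@H]2[C@H](O)C1 | intermediate
4 | 5-O-triflate of 3 | COC(=O)C1=C[C@H]2OC(C)(C)O[C@H]2[C@H](OS(=O)(=O)C(F)(F)F)C1 | intermediate
5 | methyl (3aR,7aS)-2,2-dimethyl-3a,7a-dihydro-1,3-benzodioxole-5-carboxylate | COC(=O)C1=C[C@H]2OC(C)(C)O[C@H]2C=C1 | intermediate
6 | [(3aR,7aS)-2,2-dimethyl-3a,7a-dihydro-1,3-benzodioxol-5-yl]methanol | OCC1=C[C@H]2OC(C)(C)O[C@H]2C=C1 | intermediate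
7 | endoperoxide of 6, O–O bridge across the diene termini on the face opposite the acetonide | OCC1=C[C@H]2OO[C@@H]1[C@H]3OC(C)(C)O[C@@H]23 | intermediate
8 | (4S,5R,6R)-4-hydroxy-3-(hydroxymethyl)-5,6-(isopropylidenedioxy)cyclohex-2-en-1-one (4-OH trans to the acetonide oxygens) | OCC1=CC(=O)[C@@H]2OC(C)(C)O[C@@H]2[C@H]1O | intermediate
9 | di-tert-butylsilylene acetal of 8 (stereocentres as in 8) | O=C1C=C2CO[Si](C(C)(C)C)(C(C)(C)C)O[C@@H]2[C@H]3OC(C)(C)O[C@@H]13 | intermediate
10 | cis-5,6-diol from 9 (silylene kept, stereocentres as in 8) | O=C1C=C2CO[Si](C(C)(C)C)(C(C)(C)C)O[C@@H]2[C@@H](O)[C@H]1O | intermediate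
11 | 5,6-cyclic methyl orthoacetate of 10 (epimers at the orthoester carbon) | O=C1C=C2CO[Si](C(C)(C)C)(C(C)(C)C)O[C@@H]2[C@H]3OC(C)(OC)O[C@@H]13 | intermediate
12 | 5-O-acetyl-6-bromo compound, C6 inverted, Br trans to OAc | O=C1C=C2CO[Si](C(C)(C)C)(C(C)(C)C)O[C@@H]2[C@@H](OC(C)=O)[C@@H]1Br | intermediate
13 | 5,6-epoxide, oxygen on the face of the former diol, anti to C4–O (silylene kept) | O=C1C=C2CO[Si](C(C)(C)C)(C(C)(C)C)O[C@@H]2[C@H]3O[C@@H]13 | intermediate
14 | 2-iodo derivative of 13 | O=C1C(I)=C2CO[Si](C(C)(C)C)(C(C)(C)C)O[C@@H]2[C@H]3O[C@@H]13 | intermediate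
15 | (E)-prop-1-enylboronic acid | C/C=C/B(O)O | starting material
16 | 2-[(E)-prop-1-enyl] derivative of 13 | O=C1C(/C=C/C)=C2CO[Si](C(C)(C)C)(C(C)(C)C)O[C@@H]2[C@H]3O[C@@H]13 | intermediate
17 | (4S,5R,6R)-5,6-epoxy-4-hydroxy-3-(hydroxymethyl)-2-[(E)-prop-1-enyl]cyclohex-2-en-1-one | O=C1C(/C=C/C)=C(CO)[C@H](O)[C@H]2O[C@@H]12 | intermediate
18 | 3-formyl analogue of 17 (dienal) | O=C1C(/C=C/C)=C(C=O)[C@H](O)[C@H]2O[C@@H]12 | intermediate
19 | (2R)-2-methyl-2H-pyran fused to the epoxyquinol ring, methyl on the same face as the epoxide oxygen | C[C@H]1OC=C2[C@H](O)[C@H]3O[C@H]3C(=O)C2=C1 | intermediate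
20 | epoxytwinol A | C[C@H]1O[C@H]2C3=C(C(=O)[C@@H]4O[C@@H]4[C@H]3O)[C@@H]1[C@H]1C3=C([C@H](O)[C@H]4O[C@H]4C3=O)[C@@H]2O[C@@H]1C | target

## Step count and risks

Total step count: 11. Longest linear sequence: 11 (1 → 20).

**Step 4, regiochemistry of the Kornblum–DeLaMare step.** Only sterics and enone stability favour loss of the bridgehead H remote from CH2OH. If too much of the 2-(hydroxymethyl) enone forms, the base-induced differentiation is dropped. The fallback sets out from 6. It is photooxygenated as before and endoperoxide 7 is reduced in the flask with thiourea in MeOH to the cis-1,4-diol triol F1. t-Bu2Si(OTf)2/2,6-lutidine can close a six-membered ring only across CH2OH and the neighbouring secondary OH, which gives the silylene alcohol F2 with the remote allylic OH free. MnO2 (or Dess–Martin periodinane) oxidises that alcohol, and the route is rejoined at 9. This costs one extra step.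

**Step 7, cis-diol to epoxide with retention next to an enolisable, eliminable ketone.** If the acetoxonium route gives elimination or aromatisation, the fallback sets out from 10 and avoids the dioxolanylium ion. 4-Nitrobenzenesulfonyl chloride/Et3N at 0 °C sulfonylates the more acidic and less hindered α-keto hydroxyl to give the 6-O-nosylate F3. LiBr in acetone displaces it by SN2 with inversion to the trans-bromohydrin F4. K2CO3 (or Ag2O) then closes the ring with a second inversion, and the route is rejoined at 13.

**Step 11, [4+4] against [4+2].** With the free hydroxyl, the hydrogen-bond-organised Diels–Alder dimers (epoxyquinols A and B) dominate. Epoxytwinol A is expected only as a minor dimer, on the order of 10 %, and has to be separated by chromatography.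

The fallback sets out from 17.
- 17 is oxidised with MnO2 at high dilution (≤0.01 M in CH2Cl2), where 18/19 persist.
- The solution is treated with excess i-Pr2SiCl2/imidazole at 0 °C to give the chlorosilyl ether F5.
- F5 is hydrolysed on NaHCO3 work-up to the alkoxysilanol 2H-pyran F6.
- Capping the carbinol removes the hydrogen bond that organises the [4+2] transition state, and the silanol OH pairs two pyrans head-to-head.
- Concentration to a neat film therefore gives mainly the bis(silanol) [4+4] dimer F7.
- Et3N·3HF in MeCN removes the silicon groups, and the route is rejoined at 20.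

## Further compounds

F1 | step 4 | (1S-type) cis-1,4-diol triol: 6 carrying two new OH groups at the former diene termini, both on the face opposite the acetonide | OCC1=C[C@@H](O)[C@@H]2OC(C)(C)O[C@@H]2[C@H]1O
F2 | step 4 | di-tert-butylsilylene acetal of F1 across CH2OH and the adjacent secondary OH, remote allylic OH free | O[C@@H]1C=C2CO[Si](C(C)(C)C)(C(C)(C)C)O[C@@H]2[C@H]3OC(C)(C)O[C@@H]13
F3 | step 7 | 6-O-(4-nitrobenzenesulfonate) of 10 | O=C1C=C2CO[Si](C(C)(C)C)(C(C)(C)C)O[C@@H]2[C@@H](O)[C@H]1OS(=O)(=O)c3ccc(cc3)[N+](=O)[O-]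
F4 | step 7 | trans-6-bromo-5-hydroxy compound (C6 inverted) | O=C1C=C2CO[Si](C(C)(C)C)(C(C)(C)C)O[C@@H]2[C@@H](O)[C@@H]1Br
F5 | step 11 | O-(chlorodiisopropylsilyl) ether of 19 | C[C@H]1OC=C2[C@H](O[Si](Cl)(C(C)C)C(C)C)[C@H]3O[C@H]3C(=O)C2=C1
F6 | step 11 | O-(hydroxydiisopropylsilyl) ether of 19 (alkoxysilanol 2H-pyran) | C[C@H]1OC=C2[C@H](O[Si](O)(C(C)C)C(C)C)[C@H]3O[C@H]3C(=O)C2=C1
F7 | step 11 | bis[O-(hydroxydiisopropylsilyl)] ether of epoxytwinol A | C[C@H]1O[C@H]2C3=C(C(=O)[C@@H]4O[C@@H]4[C@H]3O[Si](O)(C(C)C)C(C)C)[C@@H]1[C@H]1C3=C([C@H](O[Si](O)(C(C)C)C(C)C)[C@H]4O[C@H]4C3=O)[C@@H]2O[C@@H]1C
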